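The route rests on disconnecting the heterocyclic C-ring of the upper (fisetinidol) unit across C2–C3 and C4–C4a. A catalytic asymmetric oxa-Povarov-type formal [4+2] cycloaddition joins an O-aryl oxocarbenium ion (C4a=C8a–O1=C2, from resorcinol monobenzyl ether and 3,4-dibenzyloxybenzaldehyde) with the C3=C4 double bond of an (E)-enol acetate installed at C8 of benzyl-protected (+)-afzelechin. It exploits the fact that C4 is benzylic to the phloroglucinol-type A-ring of the lower unit, which polarises the enol acetate to bond through C3 and stabilises the C4 cation that the resorcinol ring then captures. One operation thus builds the pyran ring and its three contiguous stereocentres (2R,3S,4S).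

Key step: step 7

Assumption: (+)-afzelechin (2R,3S) is bought as a chiral-pool natural product, and the enantiomer of the chiral acid that gives the (2R,3S,4S) sense in step 7 has to be found by screening.

Step 1
Reactants: 1 (+)-afzelechin
Product: 2 5,7,4'-tri-O-benzylafzelechin
Conditions: BnBr (3.1 equiv), K2CO3, DMF, rt
Reagents that add atoms: benzyl bromide, BrCc1ccccc1
Why: Williamson O-benzylation under carbonate conditions alkylates only the three phenolic hydroxyls and leaves the secondary 3-OH and both stereocentres untouched.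

Step 2
Reactants: 2 5,7,4'-tri-O-benzylafzelechin
Product: 3 8-bromo-5,7,4'-tri-O-benzylafzelechin
Conditions: NBS (1.0 equiv), CH2Cl2, −20 °C → rt
Reagents that add atoms: N-bromosuccinimide, O=C1CCC(=O)N1Br
Why: Electrophilic aromatic bromination of the phloroglucinol-type A-ring should occur at C8, the usual site of NBS attack on 5,7-di-O-benzyl flavan-3-ols, and creates no stereocentre.

Step 3
Reactants: 3 8-bromo-5,7,4'-tri-O-benzylafzelechin; 4 (E)-2-(2-ethoxyvinyl)-4,4,5,5-tetramethyl-1,3,2-dioxaborolane
Product: 5 8-[(E)-2-ethoxyvinyl]-5,7,4'-tri-O-benzylafzelechin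
Conditions: Pd(OAc)2 (5 mol%), SPhos (10 mol%), K3PO4, dioxane/H2O, 80 °C
Reagents that add atoms: none
Why: Suzuki–Miyaura coupling proceeds with retention of the (E)-alkenyl geometry, and the electron-rich biaryl phosphine should cope with the di-ortho-substituted, electron-rich aryl bromide.

Step 4
Reactants: 5 8-[(E)-2-ethoxyvinyl]-5,7,4'-tri-O-benzylafzelechin
Product: 6 (5,7,4'-tri-O-benzylafzelechin-8-yl)acetaldehyde
Conditions: 1 M HCl, THF, 0 °C → rt
Reagents that add atoms: water, O
Why: Acid-catalysed enol ether hydrolysis (C-protonation, hydration, loss of ethanol) unmasks the arylacetaldehyde under conditions that benzyl ethers and the flavan ring tolerate.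

Step 5
Reactants: 6 (5,7,4'-tri-O-benzylafzelechin-8-yl)acetaldehyde
Product: 7 (E)-2-(3-O-acetyl-5,7,4'-tri-O-benzylafzelechin-8-yl)vinyl acetate
Conditions: Ac2O (4 equiv), Et3N, DMAP (cat.), CH2Cl2, 0 °C → rt
Reagents that add atoms: acetic anhydride, CC(=O)OC(C)=O
Why: O-acylation of the easily formed, aryl-conjugated aldehyde enolate (and of the 3-OH) gives the enol acetate, the (E)-isomer being favoured because the di-ortho-substituted aryl ring disfavours the (Z)-enolate.

Step 6
Reactants: 8 3,4-bis(benzyloxy)benzaldehyde; 9 3-(benzyloxy)phenol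
Product: 11 3,4-bis(benzyloxy)benzaldehyde bis[3-(benzyloxy)phenyl] acetal, via 3,4-bis(benzyloxy)benzal chloride 10 (not isolated)
Conditions: SOCl2 (1.5 equiv), DMF (cat.), CH2Cl2, 0 °C → rt, evaporate; then 9 (2.2 equiv), K2CO3 (3 equiv), DMF, 0 °C → rt
Reagents that add atoms: 3-(benzyloxy)phenol (second equivalent of 9), Oc1cccc(OCc2ccccc2)c1
Why: Deoxydichlorination of the aldehyde by the Vilsmeier-type reagent, followed by double Williamson-type O-alkylation in which two molecules of the phenoxide of 9 displace the two chlorides of 10 in turn, gives the symmetrical diaryl acetal, whose two identical leaving groups make later ionisation to the O-aryl oxocarbenium ion unambiguous.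

Step 7
Reactants: 7 (E)-2-(3-O-acetyl-5,7,4'-tri-O-benzylafzelechin-8-yl)vinyl acetate; 11 3,4-bis(benzyloxy)benzaldehyde bis[3-(benzyloxy)phenyl] acetal
Product: 14 3-O-acetyl-7,3',4'-tri-O-benzylfisetinidol-(4α→8)-3-O-acetyl-5,7,4'-tri-O-benzylafzelechin, via oxocarbenium ion 12 (not isolated), via benzylic cation 13 (not isolated)
Conditions: chiral BINOL-derived N-triflyl imidodiphosphorimidate (IDPi) Brønsted acid (5 mol%), 11 (1.3 equiv), 4 Å MS, CH2Cl2, −60 → −40 °C
Reagents that add atoms: none
Why: Proposed new method: the confined chiral acid ionises acetal 11 (loss of 3-benzyloxyphenol) to the (E)-O-aryl oxocarbenium ion 12, paired with the chiral imidodiphosphorimidate anion; the enol acetate of 7 attacks C2 of 12 with its acetoxy-bearing carbon (Prins-type step) to give the C4 benzylic cation 13, which is stabilised as a quinone-methide-type cation by the 5,7-dibenzyloxy A-ring of the afzelechin unit and is then captured by the resorcinol ring (Friedel–Crafts step). The closest known reactions are the Lewis-acid-promoted oxa-Povarov reaction of aryl oxocarbenium ions with alkenes and the chiral-acid-catalysed aza-Povarov reaction; chiral-anion control of the oxygen variant and an enol ester as the 2π partner are not established. The new pyran ring closes by a six-membered Friedel–Crafts alkylation, 6-exo-trig at the cationic C4 with the arene C4a=C8a bond inside the ring, so that the overall change is a formal [4+2] cycloaddition. C2 and C3 are set together in the first C–C bond formation, their absolute sense by the face of 12 that the chiral anion leaves open (catalyst control) and their trans relation by the endo-aryl approach of the (E)-alkene typical of Povarov reactions; C4 is relayed from C3, because the chair-like closing transition state keeps all three substituents pseudo-equatorial and the 3-acetoxy carbonyl shields the syn face of the cation, which should give the 3,4-trans (2,4-cis) ring. The step needs C3 (not C4) of the alkene to be the nucleophile, secured by the weak acyloxy donor against the strongly donating trioxygenated aryl group; ring closure para (not ortho) to the benzyloxy group of the resorcinol ring, secured by sterics; and independence from the remote afzelechin stereocentres, which are too far from the reacting alkene to compete with the catalyst.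

Step 8
Reactants: 14 3-O-acetyl-7,3',4'-tri-O-benzylfisetinidol-(4α→8)-3-O-acetyl-5,7,4'-tri-O-benzylafzelechin
Product: 15 7,3',4'-tri-O-benzylfisetinidol-(4α→8)-5,7,4'-tri-O-benzylafzelechin
Conditions: K2CO3 (cat.), MeOH/THF, rt
Reagents that add atoms: none
Why: Zemplén-type transesterification removes both secondary acetates without touching the benzyl ethers, and no centre is epimerisable while all phenols are protected.

Step 9
Reactants: 15 7,3',4'-tri-O-benzylfisetinidol-(4α→8)-5,7,4'-tri-O-benzylafzelechin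
Product: 16 fisetinidol-(4α→8)-afzelechin (target)
Conditions: H2 (1 atm), Pd(OH)2/C, THF/MeOH, rt
Reagents that add atoms: none
Why: Catalytic hydrogenolysis cleaves all six benzyl aryl ethers, while the 5-deoxy interflavanyl C4–C8 bond and the pyran C2–O bonds should survive Pearlman conditions at ambient pressure.

Compound list

1 | (+)-afzelechin, (2R,3S)-2-(4-hydroxyphenyl)chromane-3,5,7-triol | Oc1ccc([C@H]2Oc3cc(O)cc(O)c3C[C@@H]2O)cc1 | starting material
2 | 5,7,4'-tri-O-benzylafzelechin, (2R,3S)-5,7-bis(benzyloxy)-2-[4-(benzyloxy)phenyl]chroman-3-ol | O(Cc1ccccc1)c1ccc([C@H]2Oc3cc(OCc4ccccc4)cc(OCc4ccccc4)c3C[C@@H]2O)cc1 | intermediate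
3 | 8-bromo-5,7,4'-tri-O-benzylafzelechin (2R,3S) | O(Cc1ccccc1)c1ccc([C@H]2Oc3c(c(OCc4ccccc4)cc(OCc4ccccc4)c3Br)C[C@@H]2O)cc1 | intermediate
4 | (E)-2-(2-ethoxyvinyl)-4,4,5,5-tetramethyl-1,3,2-dioxaborolane | CCO/C=C/B1OC(C)(C)C(C)(C)O1 | starting material
5 | 8-[(E)-2-ethoxyvinyl]-5,7,4'-tri-O-benzylafzelechin (2R,3S) | O(Cc1ccccc1)c1ccc([C@H]2Oc3c(c(OCc4ccccc4)cc(OCc4ccccc4)c3/C=C/OCC)C[C@@H]2O)cc1 | intermediate
6 | (5,7,4'-tri-O-benzylafzelechin-8-yl)acetaldehyde (2R,3S) | O(Cc1ccccc1)c1ccc([C@H]2Oc3c(c(OCc4ccccc4)cc(OCc4ccccc4)c3CC=O)C[C@@H]2O)cc1 | intermediate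
7 | (E)-2-(3-O-acetyl-5,7,4'-tri-O-benzylafzelechin-8-yl)vinyl acetate (2R,3S) | O(Cc1ccccc1)c1ccc([C@H]2Oc3c(c(OCc4ccccc4)cc(OCc4ccccc4)c3/C=C/OC(C)=O)C[C@@H]2OC(C)=O)cc1 | intermediate
8 | 3,4-bis(benzyloxy)benzaldehyde | O=Cc1ccc(OCc2ccccc2)c(OCc2ccccc2)c1 | starting material
9 | 3-(benzyloxy)phenol | Oc1cccc(OCc2ccccc2)c1 | starting material
10 | 3,4-bis(benzyloxy)benzal chloride, 4-(dichloromethyl)-1,2-bis(benzyloxy)benzene | ClC(Cl)c1ccc(OCc2ccccc2)c(OCc2ccccc2)c1 | intermediate (not isolated)
11 | 3,4-bis(benzyloxy)benzaldehyde bis[3-(benzyloxy)phenyl] acetal, built from one unit of 8 and two units of 9 | C(Oc1cccc(OCc2ccccc2)c1)(Oc1cccc(OCc2ccccc2)c1)c1ccc(OCc2ccccc2)c(OCc2ccccc2)c1 | intermediate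
12 | (E)-[3-(benzyloxy)phenyl][3,4-bis(benzyloxy)benzylidene]oxonium, the O-aryl oxocarbenium ion | c1ccccc1COc1cccc(c1)/[O+]=C/c1ccc(OCc2ccccc2)c(OCc2ccccc2)c1 | intermediate (not isolated)
13 | C4 benzylic cation after C2–C3 bond formation, open chain, new centres as in 14 | O(Cc1ccccc1)c1ccc([C@H]2Oc3c(c(OCc4ccccc4)cc(OCc4ccccc4)c3[CH+][C@H](OC(C)=O)[C@H](Oc3cccc(OCc4ccccc4)c3)c3ccc(OCc4ccccc4)c(OCc4ccccc4)c3)C[C@@H]2OC(C)=O)cc1 | intermediate (not isolated)
14 | 3-O-acetyl-7,3',4'-tri-O-benzylfisetinidol-(4α→8)-3-O-acetyl-5,7,4'-tri-O-benzylafzelechin, upper unit (2R,3S,4S), lower unit (2R,3S) | O(Cc1ccccc1)c1ccc([C@H]2Oc3c(c(OCc4ccccc4)cc(OCc4ccccc4)c3[C@@H]3c4ccc(OCc5ccccc5)cc4O[C@H](c4ccc(OCc5ccccc5)c(OCc5ccccc5)c4)[C@H]3OC(C)=O)C[C@@H]2OC(C)=O)cc1 | intermediate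
15 | 7,3',4'-tri-O-benzylfisetinidol-(4α→8)-5,7,4'-tri-O-benzylafzelechin | O(Cc1ccccc1)c1ccc([C@H]2Oc3c(c(OCc4ccccc4)cc(OCc4ccccc4)c3[C@@H]3c4ccc(OCc5ccccc5)cc4O[C@H](c4ccc(OCc5ccccc5)c(OCc5ccccc5)c4)[C@H]3O)C[C@@H]2O)cc1 | intermediate
16 | fisetinidol-(4α→8)-afzelechin, CNP0322555.1, upper unit (2R,3S,4S), lower unit (2R,3S) | Oc1ccc([C@H]2Oc3c(c(O)cc(O)c3[C@@H]3c4ccc(O)cc4O[C@H](c4ccc(O)c(O)c4)[C@H]3O)C[C@@H]2O)cc1 | target

Total step count: 9. Longest linear sequence: 8 steps (steps 1–5 and 7–9; step 6 is the one-step side branch).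

Steps most likely to fail

Step 7 (key step, proposed new method). The strong acid may ionise the enol acetate and cause oligomerisation, the oxocarbenium ion may attack C6 of the A-ring instead of the alkene, or facial control by the catalyst may be poor. The fallback uses the known biomimetic flavan-3,4-diol condensation; it sets out from (+)-afzelechin 1 and comes back at the target 16. Commercial (+)-fustin, (2R,3R)-3,7,3',4'-tetrahydroxyflavanone, would be reduced with NaBH4 in MeOH/EtOH to the 2,3-trans-3,4-trans flavan-3,4-diol (+)-mollisacacidin F1. In 0.1 M aqueous HCl at rt, F1 should ionise at C4 and alkylate C8 of unprotected 1 anti to its own 3-OH, giving 16 directly. The 4β-linked and C6-linked isomers expected beside it would be removed on Sephadex LH-20.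

Step 5. The electron-rich arylacetaldehyde 6 may self-condense or autoxidise, and enolate O-acylation may not be fully E-selective. The fallback sets out from bromide 3 and comes back at 7 without passing through the aldehyde, fixing the E-geometry by C–C coupling. Acetylation of the 3-OH (Ac2O, pyridine) would give 3-O-acetyl-8-bromo-5,7,4'-tri-O-benzylafzelechin F2. Heck coupling with vinylboronic acid pinacol ester (Pd2(dba)3, P(t-Bu)3, Cy2NMe, dioxane) would give the (E)-alkenylboronic ester F3. KHF2 in MeOH/H2O would convert it to the potassium (E)-alkenyltrifluoroborate F4. Copper-promoted oxidative coupling of F4 with acetic acid (Cu(OAc)2, DMAP, 4 Å MS, air), which retains alkene geometry, would then give 7.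

Step 6. The ionising gem-dichloride may C-alkylate the ambident phenoxide, may stop after a single displacement and hydrolyse on work-up, or may hydrolyse back to aldehyde 8 before it reacts. The fallback reverses the polarity; it sets out from 3-(benzyloxy)phenol 9 and comes back at acetal 11. Orthoester exchange of 9 with triethyl orthoformate (cat. acid, ethanol distilled off) would give tris[3-(benzyloxy)phenyl] orthoformate F5. 3,4-Bis(benzyloxy)phenylmagnesium bromide F6, made from commercial 4-bromo-1,2-bis(benzyloxy)benzene and magnesium in THF, would displace one aryloxide from F5 at low temperature (Bodroux–Chichibabin reaction) to give 11.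

Further compounds

F1 | step 7 | (+)-mollisacacidin, (2R,3S,4R)-2-(3,4-dihydroxyphenyl)chromane-3,4,7-triol | O[C@@H]1c2ccc(O)cc2O[C@H](c2ccc(O)c(O)c2)[C@H]1O
F2 | step 5 | 3-O-acetyl-8-bromo-5,7,4'-tri-O-benzylafzelechin (2R,3S) | O(Cc1ccccc1)c1ccc([C@H]2Oc3c(c(OCc4ccccc4)cc(OCc4ccccc4)c3Br)C[C@@H]2OC(C)=O)cc1
F3 | step 5 | 3-O-acetyl-5,7,4'-tri-O-benzyl-8-[(E)-2-(4,4,5,5-tetramethyl-1,3,2-dioxaborolan-2-yl)vinyl]afzelechin (2R,3S) | O(Cc1ccccc1)c1ccc([C@H]2Oc3c(c(OCc4ccccc4)cc(OCc4ccccc4)c3/C=C/B3OC(C)(C)C(C)(C)O3)C[C@@H]2OC(C)=O)cc1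
F4 | step 5 | potassium (E)-[2-(3-O-acetyl-5,7,4'-tri-O-benzylafzelechin-8-yl)vinyl]trifluoroborate (2R,3S) | O(Cc1ccccc1)c1ccc([C@H]2Oc3c(c(OCc4ccccc4)cc(OCc4ccccc4)c3/C=C/[B-](F)(F)F)C[C@@H]2OC(C)=O)cc1.[K+]
F5 | step 6 | tris[3-(benzyloxy)phenyl] orthoformate | C(Oc1cccc(OCc2ccccc2)c1)(Oc1cccc(OCc2ccccc2)c1)Oc1cccc(OCc2ccccc2)c1
F6 | step 6 | 3,4-bis(benzyloxy)phenylmagnesium bromide | Br[Mg]c1ccc(OCc2ccccc2)c(OCc2ccccc2)c1
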